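**Assumption:** carbon labels C1–C20 follow clerodane numbering of the target (C18 = exocyclic CH2 on C4, C19 = methyl on C5, C20 = methyl on C9, C17 = methyl on C8). Compounds 1, 5 and 17 are taken as commercial. The target is (1S,5S,6S,7R,8S,9R,10R,11R).

## Retrosynthetic overview

1. Target ⇐ ester pattern set last by a 6,7→7,8 acetonide relay (6-OAc, then 7-O-isobutyryl); butenolide by acrylate ring-closing metathesis; C18 by Wittig methylenation; C11/C12 by chelation-controlled Barbier allylation of a C9 aldehyde.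
2. Key step: both carbocycles from the acyclic alkene–enal–ketone 13 in one flask. Iron-hydride hydrogen-atom transfer triggers a 6-exo radical cyclisation (ring A, C5–C10), and the resulting enolate closes ring B by aldol (C8–C9). This sets C5, C8, C9 and C10 and replaces the usual Robinson-annulation or Diels–Alder entry to the decalin.
3. 13 ⇐ Nozaki–Hiyama–Kishi union (C4–C5) of enol triflate 4 (C6/C7 from L-tartrate) with aldehyde 10 (C1 from the L-glutamic-acid lactone 5).
4. Ring order: ring A, then ring B (same flask), then the butenolide.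

## Route

Step 1
Reactants: 1 dimethyl (4R,5R)-2,2-dimethyl-1,3-dioxolane-4,5-dicarboxylate
Product: 3 1,1'-[(4R,5R)-2,2-dimethyl-1,3-dioxolane-4,5-diyl]diethanone, via bis-Weinreb amide 2 (not isolated)
Conditions: MeNH(OMe)·HCl (3 equiv), iPrMgCl (6 equiv), THF, −20 °C; then MeMgBr (3 equiv), 0 °C; aq. NH4Cl
Reagents that add atoms: N,O-dimethylhydroxylamine hydrochloride CNOC.Cl (atoms of 2); methylmagnesium bromide C[Mg]Br
Why: One-flask Weinreb ketone synthesis (ester aminolysis by the magnesium amide, then Grignard addition that stops at the chelated adduct); no stereocentre is formed and the trans-dioxolane is the thermodynamic arrangement, so the tartrate centres (future C6/C7) are kept.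

Step 2
Reactants: 3 diketone
Product: 4 1-[(4R,5R)-5-acetyl-2,2-dimethyl-1,3-dioxolan-4-yl]ethenyl trifluoromethanesulfonate
Conditions: KN(SiMe3)2 (1.0 equiv), THF, −78 °C; then PhNTf2; recovered 3 recycled
Reagents that add atoms: N-phenylbis(trifluoromethanesulfonimide) O=S(=O)(N(c1ccccc1)S(=O)(=O)C(F)(F)F)C(F)(F)F
Why: Kinetic enolisation at a methyl group and O-triflation (enol triflate formation); the two acetyl groups of C2-symmetric 3 are equivalent, so mono-triflation gives one compound and no new stereocentre.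

Step 3
Reactants: 5 (5S)-5-(hydroxymethyl)oxolan-2-one
Product: 7 ethyl (2E)-2-methyl-3-[(2S)-5-oxooxolan-2-yl]prop-2-enoate, via lactone aldehyde 6 (not isolated)
Conditions: TEMPO (10 mol %), PhI(OAc)2, CH2Cl2, rt; then Ph3P=C(CH3)CO2Et, rt
Reagents that add atoms: ethyl 2-(triphenylphosphoranylidene)propanoate CCOC(=O)C(C)=P(c1ccccc1)(c1ccccc1)c1ccccc1
Why: TEMPO oxidation followed in the same flask by E-selective Wittig olefination with the stabilised α-methyl ylide; the epimerisable aldehyde is trapped as it forms, so the future C1 centre is retained.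

Step 4
Reactants: 7 enoate lactone
Product: 8 ethyl (2E,4S)-4-hydroxy-7-[methoxy(methyl)amino]-2-methyl-7-oxohept-2-enoate
Conditions: MeNH(OMe)·HCl, AlMe3, CH2Cl2, 0 °C to rt
Reagents that add atoms: N,O-dimethylhydroxylamine hydrochloride CNOC.Cl
Why: Weinreb aminolysis of the γ-lactone by the dimethylaluminium amide (the hindered conjugated ester is not attacked); no stereocentre is touched.

Step 5
Reactants: 8 hydroxy Weinreb amide
Product: 9 ethyl (2E,4S)-4-[(tert-butyldimethylsilyl)oxy]-7-[methoxy(methyl)amino]-2-methyl-7-oxohept-2-enoate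
Conditions: TBSCl, imidazole, DMF, rt (directly after step 4)
Reagents that add atoms: tert-butyldimethylsilyl chloride CC(C)(C)[Si](C)(C)Cl
Why: Silyl ether formation, done at once to stop relactonisation; no stereocentre is changed.

Step 6
Reactants: 9 silyl ether
Product: 10 (4S,5E)-4-[(tert-butyldimethylsilyl)oxy]-7-hydroxy-6-methylhept-5-enal
Conditions: iBu2AlH (3.5 equiv), CH2Cl2, −78 °C; aq. potassium sodium tartrate
Reagents that add atoms: none
Why: Hydride reduction in which the Weinreb amide stops at the chelated hemiaminal (aldehyde on work-up) while the enoate goes to the allylic alcohol; no stereocentre is changed.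

Step 7
Reactants: 10 hydroxy aldehyde; 4 enol triflate
Product: 11 seco diol CH3CO–C7H(O)–C6H(O)(acetonide)–C5(=CH2)–C4H(OH)–CH2CH2–C1H(OTBS)–CH=C(CH3)–CH2OH; 1S,4S,6S,7R; 9E
Conditions: CrCl2 (3 equiv), NiCl2 (5 mol %), (R)-configured sulfonamide–oxazoline ligand (3.3 equiv), Et3N, THF, rt
Reagents that add atoms: none
Why: Nozaki–Hiyama–Kishi coupling (the alkenylchromium adds only to the aldehyde; ketone and free hydroxyl are tolerated); C4 is set by the chiral ligand on chromium (antipode chosen for 4S), and because C4 is oxidised in step 11 a modest diastereomer ratio is tolerable.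

Step 8
Reactants: 11 seco diol
Product: 12 (2E,4S,7S)-8-[(4S,5R)-5-acetyl-2,2-dimethyl-1,3-dioxolan-4-yl]-4-[(tert-butyldimethylsilyl)oxy]-7-hydroxy-2-methylnona-2,8-dienal
Conditions: TEMPO (20 mol %), PhI(OAc)2, CH2Cl2, rt
Reagents that add atoms: none
Why: TEMPO-catalysed oxidation, selective for the primary allylic alcohol over the hindered secondary one; no stereocentre is changed.

Step 9
Reactants: 12 hydroxy enal
Product: 13 (2E,4S,7S)-8-[(4S,5R)-5-acetyl-2,2-dimethyl-1,3-dioxolan-4-yl]-4-[(tert-butyldimethylsilyl)oxy]-2-methyl-7-[(trimethylsilyl)oxy]nona-2,8-dienal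
Conditions: TMSCl, imidazole, CH2Cl2, 0 °C; Et3N-buffered silica
Reagents that add atoms: chlorotrimethylsilane C[Si](C)(C)Cl
Why: Silylation of the C4 hydroxyl, a temporary mask that prevents oxa-Michael addition to the enal and hemiketal formation with the ketone before the cyclisation.

Step 10
Reactants: 13 alkene–enal–ketone
Product: 15 decalin hydroxy aldehyde (1-OTBS; 4-OH; 6,7-O-isopropylidene; 8-OH; C9 formyl; 4S; C1 and C5–C10 as in the target), via aldol trimethylsilyl ether 14 (not isolated)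
Conditions: Fe(acac)3 (30 mol %), PhSiH3 (2.5 equiv), EtOH/(CH2OH)2 5:1, 0.01 M, degassed, Ar, rt; then 10% aq. citric acid, THF
Reagents that add atoms: none
Why: Iron-hydride hydrogen-atom transfer to the 1,1-disubstituted alkene gives the C5 tertiary radical, which closes ring A by 6-exo Giese cyclisation onto the enal through a chair with both silyloxy groups, the enal and the dioxolanyl arm equatorial (C19 axial, H-10 trans to it); the iron enolate then closes ring B by intramolecular aldol onto the methyl ketone through a chair, metal-bridged transition state (C17 equatorial, C8–O axial and gauche to the equatorial formyl, C20 axial), with reversibility of the aldol expected to funnel material to this chelated trans-decalin.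

Step 11
Reactants: 15 decalin hydroxy aldehyde
Product: 16 decalin keto aldehyde (C4 ketone; otherwise as 15)
Conditions: Dess–Martin periodinane, CH2Cl2, 0 °C to rt
Reagents that add atoms: none
Why: Dess–Martin oxidation of the only secondary alcohol (tertiary 8-OH and the aldehyde are inert) removes the temporary C4 centre.

Step 12
Reactants: 17 ethyl 2-(bromomethyl)prop-2-enoate
Product: 18 2-(bromomethyl)prop-2-en-1-ol
Conditions: iBu2AlH (2.2 equiv), CH2Cl2, −78 °C
Reagents that add atoms: none
Why: 1,2-Hydride reduction of the ester to the allylic alcohol with the allylic bromide retained.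

Step 13
Reactants: 16 decalin keto aldehyde; 18 2-(bromomethyl)prop-2-en-1-ol
Product: 19 Barbier adduct (C4 ketone; C11H(OH)–C12H2–C(=CH2)–CH2OH side chain; 11R)
Conditions: indium powder (3 equiv), 18 (3 equiv), THF/H2O 3:1, rt
Reagents that add atoms: none
Why: Indium-mediated Barbier allylation, selective for the aldehyde over the neopentyl ketone; indium bridges the axial 8-OH and the formyl oxygen and the allyl group enters from the face away from C10/C1, giving 11R.

Step 14
Reactants: 19 Barbier adduct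
Product: 20 4(18)-methylene triol (C4=CH2; 8-OH, 11-OH and primary allylic OH free)
Conditions: Ph3PCH3Br (8 equiv), KOtBu (7.5 equiv), THF, 0 to 60 °C
Reagents that add atoms: methyltriphenylphosphonium bromide C[P+](c1ccccc1)(c1ccccc1)c1ccccc1.[Br-]
Why: Wittig methylenation of the hindered C4 ketone with excess ylide at elevated temperature (the hydroxyls ride through as alkoxides; C5 is quaternary so nothing can epimerise or eliminate).

Step 15
Reactants: 20 methylene triol
Product: 21 primary acrylate of 20 (–CH2–C(=CH2)–CH2–O–CO–CH=CH2)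
Conditions: acryloyl chloride (1.05 equiv), iPr2NEt, CH2Cl2, −78 °C
Reagents that add atoms: acryloyl chloride C=CC(=O)Cl
Why: Selective O-acylation of the unhindered primary allylic alcohol over the neopentyl secondary and the tertiary hydroxyls.

Step 16
Reactants: 21 acrylate
Product: 22 butenolide (13-en-15,16-olide; 1-OTBS; 6,7-O-isopropylidene; 8-OH; 11-OH)
Conditions: second-generation Hoveyda–Grubbs catalyst (10 mol %), 1,4-benzoquinone (10 mol %), toluene, 0.005 M, 80 °C
Reagents that add atoms: none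
Why: Ring-closing metathesis of the acrylate with the 1,1-disubstituted alkene gives the β-substituted butenolide; the neopentyl C4 exocyclic methylene is too hindered to take part.

Step 17
Reactants: 22 butenolide
Product: 23 7,8-O-isopropylidene isomer (6-OH free; 1-OTBS; 11-OH)
Conditions: PPTS (20 mol %), acetone, 40 °C
Reagents that add atoms: none
Why: Acid-catalysed acetonide migration (intramolecular transketalisation) from the strained trans-fused 6,7-dioxolane to the cis-fused 7,8-dioxolane under thermodynamic control, which frees 6-OH and masks the tertiary 8-OH.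

Step 18
Reactants: 23 7,8-acetonide
Product: 24 1,6,11-triol 7,8-acetonide
Conditions: HF·pyridine, pyridine, THF, 0 °C to rt
Reagents that add atoms: none
Why: Fluoride desilylation of the C1 silyl ether; the cis-acetonide and the butenolide are stable to buffered HF.

Step 19
Reactants: 24 triol acetonide
Product: 25 1,6,11-triacetate 7,8-acetonide
Conditions: Ac2O, DMAP (30 mol %), pyridine, rt
Reagents that add atoms: acetic anhydride CC(=O)OC(C)=O
Why: DMAP-catalysed acetylation of the three secondary hydroxyls while O7 and O8 are masked.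

Step 20
Reactants: 25 triacetate acetonide
Product: 26 1,6,11-triacetate 7,8-diol
Conditions: AcOH/H2O 4:1, 45 °C
Reagents that add atoms: none
Why: Mild acetal hydrolysis; acetic acid is too weak to protonate the exocyclic alkene or to cleave the acetates.

Step 21
Reactants: 26 triacetate diol
Product: 27 (1S,5S,6S,7R,8S,9R,10R,11R)-1,6,11-triacetoxy-8-hydroxy-7-(2-methylpropanoyloxy)cleroda-4(18),13-dien-15,16-olide (target)
Conditions: iPrCOCl (1.5 equiv), DMAP (20 mol %), pyridine, CH2Cl2, 0 °C
Reagents that add atoms: isobutyryl chloride CC(C)C(=O)Cl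
Why: Selective acylation of the secondary equatorial 7-OH; the tertiary axial 8-OH does not react under these conditions.

## Compound list

1 | dimethyl (4R,5R)-2,2-dimethyl-1,3-dioxolane-4,5-dicarboxylate | COC(=O)[C@@H]1OC(C)(C)O[C@H]1C(=O)OC | starting material
2 | (4R,5R)-N4,N5-dimethoxy-N4,N5,2,2-tetramethyl-1,3-dioxolane-4,5-dicarboxamide | CON(C)C(=O)[C@@H]1OC(C)(C)O[C@H]1C(=O)N(C)OC | intermediate
3 | 1,1'-[(4R,5R)-2,2-dimethyl-1,3-dioxolane-4,5-diyl]diethanone | CC(=O)[C@@H]1OC(C)(C)O[C@H]1C(C)=O | intermediate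
4 | 1-[(4R,5R)-5-acetyl-2,2-dimethyl-1,3-dioxolan-4-yl]ethenyl trifluoromethanesulfonate | CC(=O)[C@@H]1OC(C)(C)O[C@H]1C(=C)OS(=O)(=O)C(F)(F)F | intermediate
5 | (5S)-5-(hydroxymethyl)oxolan-2-one | OC[C@@H]1CCC(=O)O1 | starting material
6 | (2S)-5-oxooxolane-2-carbaldehyde | O=C[C@@H]1CCC(=O)O1 | intermediate
7 | ethyl (2E)-2-methyl-3-[(2S)-5-oxooxolan-2-yl]prop-2-enoate | CCOC(=O)/C(C)=C/[C@@H]1CCC(=O)O1 | intermediate
8 | ethyl (2E,4S)-4-hydroxy-7-[methoxy(methyl)amino]-2-methyl-7-oxohept-2-enoate | CCOC(=O)/C(C)=C/[C@@H](O)CCC(=O)N(C)OC | intermediate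
9 | ethyl (2E,4S)-4-[(tert-butyldimethylsilyl)oxy]-7-[methoxy(methyl)amino]-2-methyl-7-oxohept-2-enoate | CCOC(=O)/C(C)=C/[C@@H](O[Si](C)(C)C(C)(C)C)CCC(=O)N(C)OC | intermediate
10 | (4S,5E)-4-[(tert-butyldimethylsilyl)oxy]-7-hydroxy-6-methylhept-5-enal | O=CCC[C@H](O[Si](C)(C)C(C)(C)C)/C=C(\C)CO | intermediate
11 | 1-{(4R,5S)-5-[(3S,6S,7E)-6-[(tert-butyldimethylsilyl)oxy]-3,9-dihydroxy-8-methylnona-1,7-dien-2-yl]-2,2-dimethyl-1,3-dioxolan-4-yl}ethanone | CC(=O)[C@@H]1OC(C)(C)O[C@H]1C(=C)[C@@H](O)CC[C@H](O[Si](C)(C)C(C)(C)C)/C=C(\C)CO | intermediate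
12 | (2E,4S,7S)-8-[(4S,5R)-5-acetyl-2,2-dimethyl-1,3-dioxolan-4-yl]-4-[(tert-butyldimethylsilyl)oxy]-7-hydroxy-2-methylnona-2,8-dienal | CC(=O)[C@@H]1OC(C)(C)O[C@H]1C(=C)[C@@H](O)CC[C@H](O[Si](C)(C)C(C)(C)C)/C=C(\C)C=O | intermediate
13 | (2E,4S,7S)-8-[(4S,5R)-5-acetyl-2,2-dimethyl-1,3-dioxolan-4-yl]-4-[(tert-butyldimethylsilyl)oxy]-2-methyl-7-[(trimethylsilyl)oxy]nona-2,8-dienal | CC(=O)[C@@H]1OC(C)(C)O[C@H]1C(=C)[C@@H](O[Si](C)(C)C)CC[C@H](O[Si](C)(C)C(C)(C)C)/C=C(\C)C=O | intermediate
14 | trans-decalin aldol, C4 trimethylsilyl ether (1-OTBS; 6,7-O-isopropylidene; 8-OH; C9 formyl) | C[Si](C)(C)O[C@H]1CC[C@H](O[Si](C)(C)C(C)(C)C)[C@@H]2[C@]1(C)[C@@H]3OC(C)(C)O[C@H]3[C@@](C)(O)[C@@]2(C)C=O | intermediate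
15 | trans-decalin hydroxy aldehyde (1-OTBS; 4-OH, 4S; 6,7-O-isopropylidene; 8-OH; C9 formyl) | O[C@H]1CC[C@H](O[Si](C)(C)C(C)(C)C)[C@@H]2[C@]1(C)[C@@H]3OC(C)(C)O[C@H]3[C@@](C)(O)[C@@]2(C)C=O | intermediate
16 | trans-decalin keto aldehyde (C4 ketone; otherwise as 15) | O=C1CC[C@H](O[Si](C)(C)C(C)(C)C)[C@@H]2[C@]1(C)[C@@H]3OC(C)(C)O[C@H]3[C@@](C)(O)[C@@]2(C)C=O | intermediate
17 | ethyl 2-(bromomethyl)prop-2-enoate | CCOC(=O)C(=C)CBr | starting material
18 | 2-(bromomethyl)prop-2-en-1-ol | OCC(=C)CBr | intermediate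
19 | Barbier adduct: C4 ketone, (11R)-C11H(OH)–CH2–C(=CH2)–CH2OH side chain | O=C1CC[C@H](O[Si](C)(C)C(C)(C)C)[C@@H]2[C@]1(C)[C@@H]3OC(C)(C)O[C@H]3[C@@](C)(O)[C@@]2(C)[C@H](O)CC(=C)CO | intermediate
20 | 4(18)-methylene triol | C=C1CC[C@H](O[Si](C)(C)C(C)(C)C)[C@@H]2[C@]1(C)[C@@H]3OC(C)(C)O[C@H]3[C@@](C)(O)[C@@]2(C)[C@H](O)CC(=C)CO | intermediate
21 | primary acrylate of 20 | C=C1CC[C@H](O[Si](C)(C)C(C)(C)C)[C@@H]2[C@]1(C)[C@@H]3OC(C)(C)O[C@H]3[C@@](C)(O)[C@@]2(C)[C@H](O)CC(=C)COC(=O)C=C | intermediate
22 | 1-O-TBS-6,7-O-isopropylidene-8,11-dihydroxycleroda-4(18),13-dien-15,16-olide | C=C1CC[C@H](O[Si](C)(C)C(C)(C)C)[C@@H]2[C@]1(C)[C@@H]3OC(C)(C)O[C@H]3[C@@](C)(O)[C@@]2(C)[C@H](O)CC4=CC(=O)OC4 | intermediate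
23 | 1-O-TBS-7,8-O-isopropylidene-6,11-dihydroxycleroda-4(18),13-dien-15,16-olide | C=C1CC[C@H](O[Si](C)(C)C(C)(C)C)[C@@H]2[C@]1(C)[C@H](O)[C@H]3OC(C)(C)O[C@@]3(C)[C@@]2(C)[C@H](O)CC4=CC(=O)OC4 | intermediate
24 | 7,8-O-isopropylidene-1,6,11-trihydroxycleroda-4(18),13-dien-15,16-olide | C=C1CC[C@H](O)[C@@H]2[C@]1(C)[C@H](O)[C@H]3OC(C)(C)O[C@@]3(C)[C@@]2(C)[C@H](O)CC4=CC(=O)OC4 | intermediate
25 | 1,6,11-triacetoxy-7,8-O-isopropylidenecleroda-4(18),13-dien-15,16-olide | C=C1CC[C@H](OC(C)=O)[C@@H]2[C@]1(C)[C@H](OC(C)=O)[C@H]3OC(C)(C)O[C@@]3(C)[C@@]2(C)[C@H](OC(C)=O)CC4=CC(=O)OC4 | intermediate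
26 | 1,6,11-triacetoxy-7,8-dihydroxycleroda-4(18),13-dien-15,16-olide | C=C1CC[C@H](OC(C)=O)[C@@H]2[C@]1(C)[C@H](OC(C)=O)[C@@H](O)[C@@](C)(O)[C@@]2(C)[C@H](OC(C)=O)CC4=CC(=O)OC4 | intermediate
27 | (1S,5S,6S,7R,8S,9R,10R,11R)-1,6,11-triacetoxy-8-hydroxy-7-(2-methylpropanoyloxy)cleroda-4(18),13-dien-15,16-olide | C=C1CC[C@H](OC(C)=O)[C@@H]2[C@]1(C)[C@H](OC(C)=O)[C@@H](OC(=O)C(C)C)[C@@](C)(O)[C@@]2(C)[C@@H](CC1=CC(=O)OC1)OC(C)=O | target

## Step count

Total: 21 steps. Longest linear sequence: 18 steps (5 → 27: steps 3–11 and 13–21).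

## Three steps most likely to fail

**Step 10 (radical–polar crossover bicyclisation).** This is the main risk of the route. Three things can go wrong: a 1,5-hydrogen shift from the allylic C1–H can compete with the 6-exo closure; the C5 radical can add with the other face (cis-decalin); and the aldol sense at C8/C9 depends on enolate geometry and on how tightly the metal bridges the two oxygens, so C8 or C9 epimers may form instead of the drawn isomer. The fallback sets out from 13 and returns at 15, separating the two ring closures. Ring A is closed alone under hydrogen-atom-terminated conditions (Mn(dpm)3 cat., PhSiH3, iPrOH, rt), where the α-formyl radical is quenched by hydrogen-atom transfer instead of being reduced to an enolate; this gives the ring A keto aldehyde F1 as a C9 epimer mixture. Ring B is then closed in a separate, reversible, magnesium-templated aldol (MgBr2·OEt2, Et3N, CH2Cl2, rt), which equilibrates by retro-aldol to the chelated diastereomer 14; citric acid work-up gives 15.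

**Step 13 (Barbier allylation, C11).** The aldehyde is neopentyl and flanked by the C1 silyl ether, and the 11R outcome depends on indium chelation by the 8-OH in a wet medium. The fallback sets out from 16 and returns at 19, using a Hosomi–Sakurai allylation under a firmer chelate. TiCl4 (1.1 equiv, CH2Cl2, −78 °C) binds the C8 alkoxide and the formyl oxygen, and 2-[(trimethylsilyl)methyl]allyl acetate adds from the same open face to give the hydroxy allylic acetate F2. Methanolysis of the acetate (K2CO3, MeOH, 0 °C) gives 19.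

**Step 17 (acetonide migration).** The equilibrium may not favour the 7,8-dioxolane strongly enough, or a 1,3-dioxane across O8/O11 may compete. The fallback sets out from 22 and returns at the target 27, replacing the protecting-group relay by catalyst-controlled acylation. Aqueous HF in MeCN removes the silyl ether and the acetonide to give the pentaol F3. 2-Aminoethyl diphenylborinate (10 mol %), iPrCOCl and iPr2NEt in MeCN then acylate the equatorial oxygen of the only cis-1,2-diol (O7) to give the 7-isobutyrate tetraol F4. Ac2O, DMAP and pyridine acetylate the three remaining secondary hydroxyls to give 27.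

## Further compounds

F1 | step 10 | ring A keto aldehyde (C9 epimers; C4 trimethylsilyl ether; ring B open) | C[Si](C)(C)O[C@H]1CC[C@H](O[Si](C)(C)C(C)(C)C)[C@@H](C(C)C=O)[C@]1(C)[C@@H]2OC(C)(C)O[C@H]2C(C)=O
F2 | step 13 | hydroxy allylic acetate (19 with the primary hydroxyl acetylated) | O=C1CC[C@H](O[Si](C)(C)C(C)(C)C)[C@@H]2[C@]1(C)[C@@H]3OC(C)(C)O[C@H]3[C@@](C)(O)[C@@]2(C)[C@H](O)CC(=C)COC(C)=O
F3 | step 17 | 1,6,7,8,11-pentahydroxycleroda-4(18),13-dien-15,16-olide | C=C1CC[C@H](O)[C@@H]2[C@]1(C)[C@H](O)[C@@H](O)[C@@](C)(O)[C@@]2(C)[C@H](O)CC4=CC(=O)OC4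
F4 | step 17 | 1,6,8,11-tetrahydroxy-7-(2-methylpropanoyloxy)cleroda-4(18),13-dien-15,16-olide | C=C1CC[C@H](O)[C@@H]2[C@]1(C)[C@H](O)[C@@H](OC(=O)C(C)C)[C@@](C)(O)[C@@]2(C)[C@H](O)CC4=CC(=O)OC4
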